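**Slow Z.** The slow thing in these runs was the loss of Z, and it hid a fast step. We have two earlier runs and one new flask, with the following questions.

| flask | Z | X | E | Q | remark | time |
|---|---|---|---|---|---|---|
| Saturday's | 0.50 M | 0.50 M | 0.30 M | 1.5 M | run made earlier |  |
| Friday's | 1 M | 1 M | 0.30 M | 0.75 M | run made earlier |  |
| flask | 1.0 M | 1.0 M | 0.300 M | 1.50 M |  | 15 min |

| run | time / min | J / % | G / % | Z / % |
|---|---|---|---|---|
| Saturday's | 1.00 | 2.9 | 2.6 | 46.3 |
| Saturday's | 1.33 | 3.4 | 2.3 | 45.1 |
| Saturday's | 2.00 | 5.7 | 4.4 | 43.2 |
| Saturday's | 3.00 | 7.2 | 5.7 | 38.2 |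
| Saturday's | 5.00 | 11.1 | 9.8 | 31.7 |
| Saturday's | 8.00 | 15.1 | 14.4 | 24.6 |
| Saturday's | 12.0 | 19.3 | 18.8 | 17.8 |
| Friday's | 1.00 | 2.8 | 0.4 | 45.9 |
| Friday's | 2.00 | 4.9 | 3.9 | 42.3 |
| Friday's | 3.00 | 6.8 | 5.7 | 39.7 |
| Friday's | 6.00 | 8.7 | 8.1 | 34.0 |
| Friday's | 12.0 | 10.5 | 11.6 | 31.8 |

(each reading ± 0.5 percentage points)

- L is single-handed; Z and X are mirror images of each other, charged as a racemate, each of them at the stated concentration
- solid, in amounts per volume of the solution: Q
- at the start none of Q is in solution
- an excess is the difference of the two amounts in percent of their sum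
- an excess is below zero if the other one leads
- the handed part of L does not stay in what it makes, so the products of the two hands are mirror images too

* excess of J over G in the product at 1.5 min
* excess of J over G in the product at 15 min
* part of the Z and X charged together that has reacted at 15 min

In Saturday's run I read pseudo-first-order constants of 0.0861 min⁻¹ for Z and 0.0105 min⁻¹ for X, so Z went faster. Even so, J stood at 19.3% and G at 18.8% at 12.0 min, so I took J and G to be turning into each other.

**Swap rate.** In a steady state, the difference in making J and G is balanced by the swap. I therefore divided that difference in rates by the standing J minus G, and time dropped out. This gave the swap rate, the rate at which a difference between J and G decays, as 1.85 min⁻¹. It is a rough reading, taken at 3.00 min on a difference of 1.5 percentage points. Its half-time, 0.375 min, is shorter than 15 min, so the excess should follow the rates: the Z part times its constant, minus the X part times its constant, divided by the swap rate and the reacted part.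

**First instants.** I carried Saturday's constants to the new flask, which has the same Q and E. At 1.5 min my rule gave an excess of 25.8%.

**The middle.** At 7.50 min Z had thinned and product had grown, and my excess fell to 3.47%.

**The end.** Friday's run reached 22.1% product, close to its Q minus E, 22.5% of the charge. The same budget in the new flask is 60.0%, above my reacted part of 43.5%. My excess at 15 min was 0.913%.

**The forecast.** It said 22%, 0.7% and 43%, both excesses lower than mine, judging that the “solid probably just lasts or nearly so”.

**The result.** The flask gave 21.1%, 0.709% and 43.5%.

    L + Z → J (k = 0.00400 M⁻¹ s⁻¹)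
    L + X → G (k = 4.60 × 10⁻⁴ M⁻¹ s⁻¹)
    J ⇌ G (k = 0.0200 s⁻¹)
    L + E → D (k = 0.0340 M⁻¹ s⁻¹)
    Q ⇌ L, rate k5*(cs5 - [L]) while solid is left; crystals form when [L] > cs5 (solubility = 0.370 M, k = 0.380 s⁻¹)

The relaxation half-life of J and G, 0.289 min, was shorter than 15 min. Keeping to what I had read and leaving the scheme's constants aside, I scaled Saturday's two constants by the flask's L at 15.0 min, 0.330 M, over its L at 7.50 min, 0.368 M, and divided by my swap rate of 1.85 min⁻¹ and the reacted part, which gave 0.793% against the 0.709% of the flask. The neighbour flask with 0.75 M of E had, at 15.0 min, L at 0.0806 M, Z at 21.2% and X at 45.3%, with 33.5% reacted. The same division, with its L taken over the same 0.368 M, gives 0.477%, and that flask gave 0.412%.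

Readings and results are calculated from invented constants, noise included.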